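Over the same stretch of readings the midnight run lost more substrate than the dusk run, 20 percentage points against 7.7 points. With little material to spend, you have to choose the next charge from that.

| flask | substrate | remark | time |
|---|---|---|---|
| dusk | 0.47 M | run made earlier |  |
| midnight | 2.8 M | run made earlier |  |
| Tuesday's | 1.0 M |  | 8.0 h |
| Monday's | 2.5 M |  | 8.0 h |
| Saturday's | 1.5 M |  | 8.0 h |
| Thursday's | 0.40 M |  | 8.0 h |

| run | time / h | ring / % | substrate / % |
|---|---|---|---|
| dusk | 0.417 | 38.4 | 56.7 |
| dusk | 1.00 | 39.8 | 54.9 |
| dusk | 2.50 | 38.1 | 52.6 |
| dusk | 6.00 | 36.0 | 49.0 |
| midnight | 0.417 | 32.7 | 50.3 |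
| midnight | 1.00 | 32.6 | 46.3 |
| midnight | 2.50 | 29.2 | 41.1 |
| midnight | 6.00 | 23.2 | 30.7 |

(scatter of a reading: 0.5 percentage points)

- the earlier runs were read with a standard deviation of 0.5 points

- the flasks put in order of amount of ring, in percent of the substrate charged, best first, at 8.0 h (Tuesday's / Monday's / Saturday's / Thursday's)
- the amount of ring, in percent of the substrate charged of the flask you put first, at 8.0 h
- the amount of ring, in percent of the substrate charged of the flask you put last, at 8.0 h

Write a for the fraction of the charge standing as substrate and r for the fraction standing as ring. Divide one by the other: at 0.417 h that gives 0.677 in the dusk run and 0.650 in the midnight run, but from 1.00 h on it lies between 0.704 and 0.756 in both runs, so after the first reading time nearly drops out. Pooling the last two readings of both runs gives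

R = r / a = 0.730

Call R the ring ratio, the ring held per substrate held. At the last reading, the dusk run alone gives 0.735 and the midnight run alone gives 0.756, although their charges are 0.47 M and 2.8 M. So I take, for the next flask,

r = R × a

Your choice then becomes which charge keeps the most substrate. At 6.00 h the dusk run kept 49.0% and the midnight run 30.7%. I would therefore make Thursday's, the lowest charge, and I commit to an order that follows rising charge, without a figure of my own.

The forecast gives Thursday's > Tuesday's > Saturday's > Monday's, with 35.7% (34.5% to 37%) for the first flask and 21% (19.5% to 22.5%) for the last. It reads the ratio as 0.72 where I read 0.730, and it concludes: “Dilute is best, so the order follows increasing concentration”.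

The flasks give Thursday's > Tuesday's > Saturday's > Monday's, with Thursday's at 35.0% and Monday's at 20.3%. The order stands, both values lie inside the forecast's ranges, and Thursday's is the charge to make.

    substrate ⇌ ring (K = 0.720, k = 0.00100 s⁻¹)
    2 substrate ⇌ open dimer (K = 0.100 M⁻¹, k = 0.00240 M⁻¹ s⁻¹)
    substrate + ring → side product (k = 3.20 × 10⁻⁵ M⁻¹ s⁻¹)

In Thursday's, R times the 48.6% of substrate gives 35.5%, against 35.0% of ring. In Monday's, substrate and ring relax towards each other with a half-life, by that step by itself, of 0.0806 h, shorter than 8.0 h, which makes them a pre-equilibrium. Now leave Monday's standing until 30 h, with every amount the same. Substrate falls to 12.0% and side product stands at 78.6%. R times that substrate gives 8.76%, and the flask holds 8.63% of ring.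

The data are simulated for substances that don't exist, and the scatter is random.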